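Retrosynthesis: the C8 angelate, C14 aldehyde and C15 hydroxyl go back to protected alcohols; the lactone is cut at O–C6 and C11–C12 (loss of CO2) to a ten-membered 6-hydroxy-7-(1-borylvinyl) diene, which is cut at C1=C10 (ring-closing metathesis) and C6–C7 (allenylzinc addition) into a C1–C6/C15 enal and a C7–C14 propargylic mesylate.
Forward: the two fragments are joined at C6–C7, the ten-membered carbocycle is closed at C1=C10, and the α-methylene-γ-butyrolactone is annulated last, before acylation, oxidation and desilylation.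
Enabling feature: C6 is an allylic carbinol carbon (next to C4=C5) lying 1,3 to the sp2 carbon C11, and the five-membered lactone is cis-fused to the ten-membered ring at C6–C7; the anti-selective C6–C7 bond formation puts the C6 hydroxyl on the wrong face, so the lactone oxygen is brought in with inversion by a carboxylate generated from CO2 at C11.
Stereochemistry: C8 comes from (R)-glycidol, C7 from a Felkin–Anh alkynylation relayed through the mesylate (anti-SN2′ then syn-SE2′), C6 from the closed transition state of the allenylzinc addition followed by SN2 inversion in the key step; C4=C5 comes from a directed trans-hydroalumination/iodination and C1=C10 from ring constraint in the metathesis.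
Key step: step 16
Remark: locants C1–C15 in the explanatory text are the germacrane positions of the target skeleton (C11 lactone α-carbon, C12 lactone carbonyl, C13 exocyclic methylene, C14 formyl carbon, C15 hydroxymethyl carbon); compound names carry their own systematic locants.

Step 1
Reactants: 1 but-2-yne-1,4-diol
Product: 2 4-[(tert-butyldiphenylsilyl)oxy]but-2-yn-1-ol
Conditions: 1 (3 equiv), TBDPSCl (1 equiv), imidazole, DMF, 0 °C to rt
Reagents that add atoms: tert-butyl(chloro)diphenylsilane, CC(C)(C)[Si](Cl)(c1ccccc1)c1ccccc1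
Why: Statistical monosilylation of the symmetrical diol used in excess (imidazole-promoted silyl ether formation) leaves one propargylic hydroxyl free to direct step 2.

Step 2
Reactants: 2 4-[(tert-butyldiphenylsilyl)oxy]but-2-yn-1-ol
Product: 4 (2Z)-4-[(tert-butyldiphenylsilyl)oxy]-3-iodobut-2-en-1-ol, via cyclic vinylalanate 3 (not isolated)
Conditions: NaAlH2(OCH2CH2OMe)2, THF, 0 °C; then I2, −78 °C to 0 °C
Reagents that add atoms: iodine, II
Why: The free hydroxyl directs a trans-hydroalumination that delivers hydride to the proximal alkyne carbon and leaves aluminium on the distal one in a five-membered alanate, and iodinolysis with retention should give the Z iodide that fixes the C4=C5 geometry of the target (hydroxyl-directed alkyne hydroalumination–iodination).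

Step 3
Reactants: 4 (2Z)-4-[(tert-butyldiphenylsilyl)oxy]-3-iodobut-2-en-1-ol
Product: 5 (2E)-3-{[(tert-butyldiphenylsilyl)oxy]methyl}hepta-2,6-dien-1-ol
Conditions: but-3-enylzinc bromide (3 equiv), Pd(dppf)Cl2 (5 mol %), THF, 50 °C [dppf = 1,1′-bis(diphenylphosphino)ferrocene]
Reagents that add atoms: but-3-en-1-ylzinc bromide, C=CCC[Zn]Br
Why: Negishi sp2–sp3 coupling proceeds with retention of the vinyl iodide geometry, so the butenyl chain (C1–C3 plus the metathesis carbon) ends cis to the carbinol carbon C6.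

Step 4
Reactants: 5 (2E)-3-{[(tert-butyldiphenylsilyl)oxy]methyl}hepta-2,6-dien-1-ol
Product: 6 (2E)-3-{[(tert-butyldiphenylsilyl)oxy]methyl}hepta-2,6-dienal
Conditions: MnO2, CH2Cl2, rt
Reagents that add atoms: none
Why: MnO2 oxidises the primary allylic alcohol to the enal without touching the isolated olefin or scrambling the trisubstituted double bond.

Step 5
Reactants: 7 2,3-dibromoprop-1-ene
Product: 8 1-{[(2-bromoprop-2-en-1-yl)oxy]methyl}-4-methoxybenzene
Conditions: 4-MeOC6H4CH2OH, NaH, THF, 0 °C; then 7, 0 °C to rt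
Reagents that add atoms: 4-methoxybenzyl alcohol, COc1ccc(CO)cc1
Why: Williamson etherification by SN2 displacement of the allylic bromide leaves the vinylic bromide for halogen–lithium exchange.

Step 6
Reactants: 9 (R)-glycidol
Product: 10 triethyl{[(2S)-oxiran-2-yl]methoxy}silane
Conditions: TESCl, imidazole, CH2Cl2, 0 °C
Reagents that add atoms: chlorotriethylsilane, CC[Si](Cl)(CC)CC
Why: Silylation of the primary hydroxyl masks the alcohol for the organolithium step without touching the stereocentre (the descriptor changes from R to S by priority only).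

Step 7
Reactants: 8 1-{[(2-bromoprop-2-en-1-yl)oxy]methyl}-4-methoxybenzene, 10 triethyl{[(2S)-oxiran-2-yl]methoxy}silane
Product: 12 (2S)-4-{[(4-methoxybenzyl)oxy]methyl}-1-[(triethylsilyl)oxy]pent-4-en-2-ol, via vinyllithium 11 (not isolated)
Conditions: 8, t-BuLi (2 equiv), Et2O, −78 °C; then BF3·OEt2, 10, −78 °C
Reagents that add atoms: none
Why: Bromine–lithium exchange at −78 °C gives the vinyllithium before β-alkoxide elimination can set in, and BF3-promoted SN2 opening of the epoxide at its unsubstituted carbon forms C9–C10 and releases the C8 carbinol with the glycidol stereocentre retained.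

Step 8
Reactants: 12 (2S)-4-{[(4-methoxybenzyl)oxy]methyl}-1-[(triethylsilyl)oxy]pent-4-en-2-ol
Product: 13 (2S)-4-{[(4-methoxybenzyl)oxy]methyl}-1,2-bis[(triethylsilyl)oxy]pent-4-ene
Conditions: TESCl, imidazole, DMF, rt
Reagents that add atoms: chlorotriethylsilane, CC[Si](Cl)(CC)CC
Why: Silylation of the secondary alcohol gives the bis(triethylsilyl) ether needed for the selective oxidation of step 9 (any earlier 1,2-silyl shift is made irrelevant here).

Step 9
Reactants: 13 (2S)-4-{[(4-methoxybenzyl)oxy]methyl}-1,2-bis[(triethylsilyl)oxy]pent-4-ene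
Product: 14 (2S)-4-{[(4-methoxybenzyl)oxy]methyl}-2-[(triethylsilyl)oxy]pent-4-enal
Conditions: (COCl)2, DMSO, CH2Cl2, −78 to −30 °C; then Et3N, −78 °C to 0 °C
Reagents that add atoms: none
Why: Under Swern conditions the chlorosulfonium reagent cleaves only the unhindered primary Si–O bond and oxidises that position to the aldehyde, while the secondary silyl ether and the α-stereocentre stay intact at low temperature.

Step 10
Reactants: 14 (2S)-4-{[(4-methoxybenzyl)oxy]methyl}-2-[(triethylsilyl)oxy]pent-4-enal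
Product: 15 (3R,4S)-6-{[(4-methoxybenzyl)oxy]methyl}-4-[(triethylsilyl)oxy]-1-(trimethylsilyl)hept-6-en-1-yn-3-ol
Conditions: Me3SiC≡CH, n-BuLi, THF, −78 °C; then 14, −78 °C
Reagents that add atoms: ethynyl(trimethyl)silane, C#C[Si](C)(C)C
Why: Felkin–Anh (non-chelation) addition of the lithium acetylide anti to the α-silyloxy group should give mainly the 3,4-anti carbinol (new stereocentre 3R), the minor syn epimer being removed by chromatography.

Step 11
Reactants: 15 (3R,4S)-6-{[(4-methoxybenzyl)oxy]methyl}-4-[(triethylsilyl)oxy]-1-(trimethylsilyl)hept-6-en-1-yn-3-ol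
Product: 16 (3R,4S)-6-{[(4-methoxybenzyl)oxy]methyl}-4-[(triethylsilyl)oxy]-1-(trimethylsilyl)hept-6-en-1-yn-3-yl methanesulfonate
Conditions: MsCl, Et3N, CH2Cl2, −78 to 0 °C
Reagents that add atoms: methanesulfonyl chloride, CS(=O)(=O)Cl
Why: Sulfonylation with retention at carbon gives the propargylic mesylate required for the palladium-mediated umpolung.

Step 12
Reactants: 6 (2E)-3-{[(tert-butyldiphenylsilyl)oxy]methyl}hepta-2,6-dienal, 16 (3R,4S)-6-{[(4-methoxybenzyl)oxy]methyl}-4-[(triethylsilyl)oxy]-1-(trimethylsilyl)hept-6-en-1-yn-3-yl methanesulfonate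
Product: 18 (5E,7S,8R,9S)-5-{[(tert-butyldiphenylsilyl)oxy]methyl}-11-{[(4-methoxybenzyl)oxy]methyl}-9-[(triethylsilyl)oxy]-8-[(trimethylsilyl)ethynyl]dodeca-1,5,11-trien-7-ol, via allenylzinc mesylate 17 (not isolated)
Conditions: Pd(OAc)2 (5 mol %), PPh3 (5 mol %), Et2Zn (3 equiv), THF, −78 to −20 °C
Reagents that add atoms: none
Why: Zerovalent palladium displaces the mesylate anti-SN2′, transmetalation to zinc gives a configurationally defined allenylzinc, and its syn-SE2′ addition to the enal through a closed six-membered transition state forms C6–C7, transferring the mesylate chirality to C7 with net inversion and giving the 6,7-anti (6S) homopropargylic alcohol (palladium-catalysed propargylic umpolung, allenylzinc addition).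

Step 13
Reactants: 18 (5E,7S,8R,9S)-5-{[(tert-butyldiphenylsilyl)oxy]methyl}-11-{[(4-methoxybenzyl)oxy]methyl}-9-[(triethylsilyl)oxy]-8-[(trimethylsilyl)ethynyl]dodeca-1,5,11-trien-7-ol
Product: 19 (1S,2E,6E,9S,10R)-3-{[(tert-butyldiphenylsilyl)oxy]methyl}-7-{[(4-methoxybenzyl)oxy]methyl}-9-[(triethylsilyl)oxy]-10-[(trimethylsilyl)ethynyl]cyclodeca-2,6-dien-1-ol
Conditions: second-generation Hoveyda–Grubbs catalyst (10 mol %), 1,4-benzoquinone (20 mol %), toluene (1 mM), 80 °C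
Reagents that add atoms: none
Why: Ring-closing metathesis of the terminal olefin with the 1,1-disubstituted olefin at high dilution closes the ten-membered ring, the ring-cis (E by CIP) trisubstituted C1=C10 bond being the geometry the medium ring accommodates, while the silylated alkyne stays out of enyne metathesis.

Step 14
Reactants: 19 (1S,2E,6E,9S,10R)-3-{[(tert-butyldiphenylsilyl)oxy]methyl}-7-{[(4-methoxybenzyl)oxy]methyl}-9-[(triethylsilyl)oxy]-10-[(trimethylsilyl)ethynyl]cyclodeca-2,6-dien-1-ol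
Product: 20 (1S,2E,6E,9S,10R)-3-{[(tert-butyldiphenylsilyl)oxy]methyl}-10-ethynyl-7-{[(4-methoxybenzyl)oxy]methyl}-9-[(triethylsilyl)oxy]cyclodeca-2,6-dien-1-ol
Conditions: K2CO3, MeOH, rt
Reagents that add atoms: none
Why: Methanolysis of the alkynyl C–Si bond under mild base frees the terminal alkyne without touching the triethylsilyl ether.

Step 15
Reactants: 20 (1S,2E,6E,9S,10R)-3-{[(tert-butyldiphenylsilyl)oxy]methyl}-10-ethynyl-7-{[(4-methoxybenzyl)oxy]methyl}-9-[(triethylsilyl)oxy]cyclodeca-2,6-dien-1-ol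
Product: 22 (1S,2E,6E,9S,10R)-3-{[(tert-butyldiphenylsilyl)oxy]methyl}-7-{[(4-methoxybenzyl)oxy]methyl}-10-[1-(4,4,5,5-tetramethyl-1,3,2-dioxaborolan-2-yl)ethenyl]-9-[(triethylsilyl)oxy]cyclodeca-2,6-dien-1-ol, via alkenylalane 21 (not isolated)
Conditions: Ni(dppp)Cl2 (3 mol %), iBu2AlH (2.2 equiv), THF, 0 °C to rt; then MeOBpin, rt [dppp = 1,3-bis(diphenylphosphino)propane]
Reagents that add atoms: 2-methoxy-4,4,5,5-tetramethyl-1,3,2-dioxaborolane, COB1OC(C)(C)C(C)(C)O1
Why: Nickel-catalysed hydroalumination with the bidentate phosphine complex places aluminium on the internal alkyne carbon (α-selective), and aluminium-to-boron exchange with the methoxyboronate should give the 1,1-disubstituted alkenylboronate.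

Step 16
Reactants: 22 (1S,2E,6E,9S,10R)-3-{[(tert-butyldiphenylsilyl)oxy]methyl}-7-{[(4-methoxybenzyl)oxy]methyl}-10-[1-(4,4,5,5-tetramethyl-1,3,2-dioxaborolan-2-yl)ethenyl]-9-[(triethylsilyl)oxy]cyclodeca-2,6-dien-1-ol
Product: 24 (3aR,4S,6E,10E,11aR)-10-{[(tert-butyldiphenylsilyl)oxy]methyl}-6-{[(4-methoxybenzyl)oxy]methyl}-3-methylidene-4-[(triethylsilyl)oxy]-3a,4,5,8,9,11a-hexahydrocyclodeca[b]furan-2(3H)-one, via hydroxy acid 23 (not isolated)
Conditions: KH (1.05 equiv), THF, 0 °C; (IPr)CuCl (5 mol %), KOtBu (1.1 equiv), CO2 (1 atm), 70 °C; then Ar purge, 0 °C, PPh3, DIAD, 2,6-lutidinium triflate (2.2 equiv, slow addition), 0 °C to rt [IPr = 1,3-bis(2,6-diisopropylphenyl)imidazol-2-ylidene]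
Reagents that add atoms: carbon dioxide, O=C=O
Why: After deprotonation, boron-to-copper transmetalation of the alkoxide-activated boronate gives an alkenylcopper–carbene complex that inserts CO2 to form the C11–C12 bond (copper-catalysed carboxylation of alkenylboronic esters), and in the same flask PPh3/DIAD turn the C6 hydroxyl into an alkoxyphosphonium leaving group that the tethered carboxylate displaces to form the O–C6 bond (Mitsunobu lactonisation), so C12 and both lactone oxygens come from CO2. The γ-lactone closes in the 5-exo-tet mode. The only stereocentre formed is C6, set by SN2 inversion of the 6S carbinol installed in step 12, which turns the 6,7-anti seco compound into the cis-fused 6R lactone; C7 and C8 are not touched. The step needs inversion rather than retention and attack at C6 rather than C4: the acid is liberated slowly from its potassium salt only once the betaine is present, which suppresses retentive acyl–oxygen lactonisation, SN2′ attack at C4 would require a seven-membered ring, and the only other hydroxyl (C8) is silylated.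

Step 17
Reactants: 24 (3aR,4S,6E,10E,11aR)-10-{[(tert-butyldiphenylsilyl)oxy]methyl}-6-{[(4-methoxybenzyl)oxy]methyl}-3-methylidene-4-[(triethylsilyl)oxy]-3a,4,5,8,9,11a-hexahydrocyclodeca[b]furan-2(3H)-one
Product: 25 (3aS,4S,6E,10E,11aR)-10-{[(tert-butyldiphenylsilyl)oxy]methyl}-4-hydroxy-6-{[(4-methoxybenzyl)oxy]methyl}-3-methylidene-3a,4,5,8,9,11a-hexahydrocyclodeca[b]furan-2(3H)-one
Conditions: PPTS, MeOH, rt
Reagents that add atoms: none
Why: Acid-catalysed methanolysis removes the triethylsilyl ether selectively in the presence of the tert-butyldiphenylsilyl and 4-methoxybenzyl ethers.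

Step 18
Reactants: 25 (3aS,4S,6E,10E,11aR)-10-{[(tert-butyldiphenylsilyl)oxy]methyl}-4-hydroxy-6-{[(4-methoxybenzyl)oxy]methyl}-3-methylidene-3a,4,5,8,9,11a-hexahydrocyclodeca[b]furan-2(3H)-one
Product: 26 (3aS,4S,6E,10E,11aR)-10-{[(tert-butyldiphenylsilyl)oxy]methyl}-6-{[(4-methoxybenzyl)oxy]methyl}-3-methylidene-2-oxo-2,3,3a,4,5,8,9,11a-octahydrocyclodeca[b]furan-4-yl (2Z)-2-methylbut-2-enoate
Conditions: angelic acid, 2,4,6-Cl3C6H2COCl, Et3N, toluene, rt; then 25, 80 °C
Reagents that add atoms: (2Z)-2-methylbut-2-enoic acid (angelic acid), C/C=C(/C)C(=O)O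
Why: Yamaguchi esterification through the mixed anhydride, run without a nucleophilic catalyst, acylates the hindered C8 hydroxyl while avoiding isomerisation of the angelate to the tiglate.

Step 19
Reactants: 26 (3aS,4S,6E,10E,11aR)-10-{[(tert-butyldiphenylsilyl)oxy]methyl}-6-{[(4-methoxybenzyl)oxy]methyl}-3-methylidene-2-oxo-2,3,3a,4,5,8,9,11a-octahydrocyclodeca[b]furan-4-yl (2Z)-2-methylbut-2-enoate
Product: 27 (3aS,4S,6E,10E,11aR)-10-{[(tert-butyldiphenylsilyl)oxy]methyl}-6-(hydroxymethyl)-3-methylidene-2-oxo-2,3,3a,4,5,8,9,11a-octahydrocyclodeca[b]furan-4-yl (2Z)-2-methylbut-2-enoate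
Conditions: DDQ, CH2Cl2/pH 7 buffer, 0 °C
Reagents that add atoms: none
Why: DDQ oxidises the electron-rich benzylic ether to an oxocarbenium ion that hydrolyses to the C14 alcohol and anisaldehyde (oxidative PMB cleavage).

Step 20
Reactants: 27 (3aS,4S,6E,10E,11aR)-10-{[(tert-butyldiphenylsilyl)oxy]methyl}-6-(hydroxymethyl)-3-methylidene-2-oxo-2,3,3a,4,5,8,9,11a-octahydrocyclodeca[b]furan-4-yl (2Z)-2-methylbut-2-enoate
Product: 28 (3aS,4S,6E,10E,11aR)-10-{[(tert-butyldiphenylsilyl)oxy]methyl}-6-formyl-3-methylidene-2-oxo-2,3,3a,4,5,8,9,11a-octahydrocyclodeca[b]furan-4-yl (2Z)-2-methylbut-2-enoate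
Conditions: MnO2, CH2Cl2, rt
Reagents that add atoms: none
Why: MnO2 oxidises the only free hydroxyl, a primary allylic alcohol, to the conjugated aldehyde.

Step 21
Reactants: 28 (3aS,4S,6E,10E,11aR)-10-{[(tert-butyldiphenylsilyl)oxy]methyl}-6-formyl-3-methylidene-2-oxo-2,3,3a,4,5,8,9,11a-octahydrocyclodeca[b]furan-4-yl (2Z)-2-methylbut-2-enoate
Product: 29 (3aS,4S,6E,10E,11aR)-6-formyl-10-(hydroxymethyl)-3-methylidene-2-oxo-2,3,3a,4,5,8,9,11a-octahydrocyclodeca[b]furan-4-yl (2Z)-2-methylbut-2-enoate (CNP0173211.3)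
Conditions: HF·pyridine, pyridine, THF, 0 °C to rt
Reagents that add atoms: none
Why: Fluoride cleaves the remaining silyl ether under buffered, non-basic conditions that spare the enal, the angelate and the α-methylene lactone.

Compound list
1 | but-2-yne-1,4-diol | OCC#CCO | starting material
2 | 4-[(tert-butyldiphenylsilyl)oxy]but-2-yn-1-ol | OCC#CCO[Si](c1ccccc1)(c1ccccc1)C(C)(C)C | intermediate
3 | sodium 3-{[(tert-butyldiphenylsilyl)oxy]methyl}-2,2-bis(2-methoxyethoxy)-2,5-dihydro-1,2-oxaluminol-2-uide (cyclic vinylalanate) | [Na+].COCCO[Al-]1(OCCOC)OCC=C1CO[Si](c2ccccc2)(c2ccccc2)C(C)(C)C | intermediate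
4 | (2Z)-4-[(tert-butyldiphenylsilyl)oxy]-3-iodobut-2-en-1-ol | OC/C=C(\I)CO[Si](c1ccccc1)(c1ccccc1)C(C)(C)C | intermediate
5 | (2E)-3-{[(tert-butyldiphenylsilyl)oxy]methyl}hepta-2,6-dien-1-ol | OC/C=C(\CCC=C)CO[Si](c1ccccc1)(c1ccccc1)C(C)(C)C | intermediate
6 | (2E)-3-{[(tert-butyldiphenylsilyl)oxy]methyl}hepta-2,6-dienal | O=C/C=C(\CCC=C)CO[Si](c1ccccc1)(c1ccccc1)C(C)(C)C | intermediate
7 | 2,3-dibromoprop-1-ene | C=C(Br)CBr | starting material
8 | 1-{[(2-bromoprop-2-en-1-yl)oxy]methyl}-4-methoxybenzene | C=C(Br)COCc1ccc(OC)cc1 | intermediate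
9 | (R)-glycidol, (2R)-oxiran-2-ylmethanol | OC[C@@H]1CO1 | starting material
10 | triethyl{[(2S)-oxiran-2-yl]methoxy}silane | CC[Si](CC)(CC)OC[C@@H]1CO1 | intermediate
11 | {3-[(4-methoxybenzyl)oxy]prop-1-en-2-yl}lithium (vinyllithium) | [Li]C(=C)COCc1ccc(OC)cc1 | intermediate
12 | (2S)-4-{[(4-methoxybenzyl)oxy]methyl}-1-[(triethylsilyl)oxy]pent-4-en-2-ol | CC[Si](CC)(CC)OC[C@@H](O)CC(=C)COCc1ccc(OC)cc1 | intermediate
13 | (2S)-4-{[(4-methoxybenzyl)oxy]methyl}-1,2-bis[(triethylsilyl)oxy]pent-4-ene | CC[Si](CC)(CC)OC[C@@H](O[Si](CC)(CC)CC)CC(=C)COCc1ccc(OC)cc1 | intermediate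
14 | (2S)-4-{[(4-methoxybenzyl)oxy]methyl}-2-[(triethylsilyl)oxy]pent-4-enal | O=C[C@@H](O[Si](CC)(CC)CC)CC(=C)COCc1ccc(OC)cc1 | intermediate
15 | (3R,4S)-6-{[(4-methoxybenzyl)oxy]methyl}-4-[(triethylsilyl)oxy]-1-(trimethylsilyl)hept-6-en-1-yn-3-ol | O[C@H](C#C[Si](C)(C)C)[C@@H](O[Si](CC)(CC)CC)CC(=C)COCc1ccc(OC)cc1 | intermediate
16 | (3R,4S)-6-{[(4-methoxybenzyl)oxy]methyl}-4-[(triethylsilyl)oxy]-1-(trimethylsilyl)hept-6-en-1-yn-3-yl methanesulfonate | CS(=O)(=O)O[C@H](C#C[Si](C)(C)C)[C@@H](O[Si](CC)(CC)CC)CC(=C)COCc1ccc(OC)cc1 | intermediate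
17 | [(M,4S)-6-{[(4-methoxybenzyl)oxy]methyl}-4-[(triethylsilyl)oxy]-1-(trimethylsilyl)hepta-1,2,6-trien-1-yl]zinc methanesulfonate (allenylzinc mesylate) | CS(=O)(=O)O[Zn]C([Si](C)(C)C)=[C@]=C([H])[C@@H](O[Si](CC)(CC)CC)CC(=C)COCc1ccc(OC)cc1 | intermediate
18 | (5E,7S,8R,9S)-5-{[(tert-butyldiphenylsilyl)oxy]methyl}-11-{[(4-methoxybenzyl)oxy]methyl}-9-[(triethylsilyl)oxy]-8-[(trimethylsilyl)ethynyl]dodeca-1,5,11-trien-7-ol | C=CCC/C(CO[Si](c1ccccc1)(c1ccccc1)C(C)(C)C)=C\[C@H](O)[C@@H](C#C[Si](C)(C)C)[C@@H](O[Si](CC)(CC)CC)CC(=C)COCc1ccc(OC)cc1 | intermediate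
19 | (1S,2E,6E,9S,10R)-3-{[(tert-butyldiphenylsilyl)oxy]methyl}-7-{[(4-methoxybenzyl)oxy]methyl}-9-[(triethylsilyl)oxy]-10-[(trimethylsilyl)ethynyl]cyclodeca-2,6-dien-1-ol | O[C@H]1/C=C(/CO[Si](c2ccccc2)(c2ccccc2)C(C)(C)C)CC/C=C(/COCc2ccc(OC)cc2)C[C@H](O[Si](CC)(CC)CC)[C@@H]1C#C[Si](C)(C)C | intermediate
20 | (1S,2E,6E,9S,10R)-3-{[(tert-butyldiphenylsilyl)oxy]methyl}-10-ethynyl-7-{[(4-methoxybenzyl)oxy]methyl}-9-[(triethylsilyl)oxy]cyclodeca-2,6-dien-1-ol | O[C@H]1/C=C(/CO[Si](c2ccccc2)(c2ccccc2)C(C)(C)C)CC/C=C(/COCc2ccc(OC)cc2)C[C@H](O[Si](CC)(CC)CC)[C@@H]1C#C | intermediate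
21 | {1-[(1R,2S,3E,7E,10S)-2-{[bis(2-methylpropyl)alumanyl]oxy}-4-{[(tert-butyldiphenylsilyl)oxy]methyl}-8-{[(4-methoxybenzyl)oxy]methyl}-10-[(triethylsilyl)oxy]cyclodeca-3,7-dien-1-yl]ethenyl}bis(2-methylpropyl)alumane (alkenylalane) | CC(C)C[Al](CC(C)C)O[C@H]1/C=C(/CO[Si](c2ccccc2)(c2ccccc2)C(C)(C)C)CC/C=C(/COCc2ccc(OC)cc2)C[C@H](O[Si](CC)(CC)CC)[C@@H]1C(=C)[Al](CC(C)C)CC(C)C | intermediate
22 | (1S,2E,6E,9S,10R)-3-{[(tert-butyldiphenylsilyl)oxy]methyl}-7-{[(4-methoxybenzyl)oxy]methyl}-10-[1-(4,4,5,5-tetramethyl-1,3,2-dioxaborolan-2-yl)ethenyl]-9-[(triethylsilyl)oxy]cyclodeca-2,6-dien-1-ol | O[C@H]1/C=C(/CO[Si](c2ccccc2)(c2ccccc2)C(C)(C)C)CC/C=C(/COCc2ccc(OC)cc2)C[C@H](O[Si](CC)(CC)CC)[C@@H]1C(=C)B1OC(C)(C)C(C)(C)O1 | intermediate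
23 | 2-[(1R,2S,3E,7E,10S)-4-{[(tert-butyldiphenylsilyl)oxy]methyl}-2-hydroxy-8-{[(4-methoxybenzyl)oxy]methyl}-10-[(triethylsilyl)oxy]cyclodeca-3,7-dien-1-yl]prop-2-enoic acid (hydroxy acid, formed as its potassium salt) | O[C@H]1/C=C(/CO[Si](c2ccccc2)(c2ccccc2)C(C)(C)C)CC/C=C(/COCc2ccc(OC)cc2)C[C@H](O[Si](CC)(CC)CC)[C@@H]1C(=C)C(=O)O | intermediate
24 | (3aR,4S,6E,10E,11aR)-10-{[(tert-butyldiphenylsilyl)oxy]methyl}-6-{[(4-methoxybenzyl)oxy]methyl}-3-methylidene-4-[(triethylsilyl)oxy]-3a,4,5,8,9,11a-hexahydrocyclodeca[b]furan-2(3H)-one | C=C1C(=O)O[C@@H]2/C=C(/CO[Si](c3ccccc3)(c3ccccc3)C(C)(C)C)CC/C=C(/COCc3ccc(OC)cc3)C[C@H](O[Si](CC)(CC)CC)[C@H]12 | intermediate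
25 | (3aS,4S,6E,10E,11aR)-10-{[(tert-butyldiphenylsilyl)oxy]methyl}-4-hydroxy-6-{[(4-methoxybenzyl)oxy]methyl}-3-methylidene-3a,4,5,8,9,11a-hexahydrocyclodeca[b]furan-2(3H)-one | C=C1C(=O)O[C@@H]2/C=C(/CO[Si](c3ccccc3)(c3ccccc3)C(C)(C)C)CC/C=C(/COCc3ccc(OC)cc3)C[C@H](O)[C@H]12 | intermediate
26 | (3aS,4S,6E,10E,11aR)-10-{[(tert-butyldiphenylsilyl)oxy]methyl}-6-{[(4-methoxybenzyl)oxy]methyl}-3-methylidene-2-oxo-2,3,3a,4,5,8,9,11a-octahydrocyclodeca[b]furan-4-yl (2Z)-2-methylbut-2-enoate | C=C1C(=O)O[C@@H]2/C=C(/CO[Si](c3ccccc3)(c3ccccc3)C(C)(C)C)CC/C=C(/COCc3ccc(OC)cc3)C[C@H](OC(=O)/C(C)=C\C)[C@H]12 | intermediate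
27 | (3aS,4S,6E,10E,11aR)-10-{[(tert-butyldiphenylsilyl)oxy]methyl}-6-(hydroxymethyl)-3-methylidene-2-oxo-2,3,3a,4,5,8,9,11a-octahydrocyclodeca[b]furan-4-yl (2Z)-2-methylbut-2-enoate | C=C1C(=O)O[C@@H]2/C=C(/CO[Si](c3ccccc3)(c3ccccc3)C(C)(C)C)CC/C=C(/CO)C[C@H](OC(=O)/C(C)=C\C)[C@H]12 | intermediate
28 | (3aS,4S,6E,10E,11aR)-10-{[(tert-butyldiphenylsilyl)oxy]methyl}-6-formyl-3-methylidene-2-oxo-2,3,3a,4,5,8,9,11a-octahydrocyclodeca[b]furan-4-yl (2Z)-2-methylbut-2-enoate | C=C1C(=O)O[C@@H]2/C=C(/CO[Si](c3ccccc3)(c3ccccc3)C(C)(C)C)CC/C=C(/C=O)C[C@H](OC(=O)/C(C)=C\C)[C@H]12 | intermediate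
29 | (3aS,4S,6E,10E,11aR)-6-formyl-10-(hydroxymethyl)-3-methylidene-2-oxo-2,3,3a,4,5,8,9,11a-octahydrocyclodeca[b]furan-4-yl (2Z)-2-methylbut-2-enoate | C=C1C(=O)O[C@@H]2/C=C(/CO)CC/C=C(/C=O)C[C@H](OC(=O)/C(C)=C\C)[C@H]12 | target

Total step count: 21. Longest linear sequence: 16 steps (step 5 or step 6, then steps 7 to 21).

Steps most likely to fail

1. Step 13 (ring-closing metathesis). Intermolecular metathesis (oligomerisation) may outrun the strained ten-membered ring closure, and the hindered 1,1-disubstituted olefin may react too slowly. Fallback (sets out from 18, returns at 24): the rings are built in the opposite order, so that the cis-fused lactone holds the two olefinic arms on one face before metathesis. Desilylation of 18 (K2CO3, MeOH) gives the open-chain ethynyl carbinol F1. Nickel-catalysed α-hydroalumination and boron trapping as in step 15 give the open-chain alkenylboronate F3 by way of the open-chain bis-alane F2. The conditions of step 16 give the open-chain cis-lactone F5 by way of the open-chain hydroxy acid F4. Ring-closing metathesis of F5 (second-generation Hoveyda–Grubbs catalyst, toluene, high dilution) then delivers 24; the electron-poor α-methylene group is expected to be a poor metathesis partner.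

2. Step 16 (carboxylation and inverting lactonisation). Retentive acyl–oxygen lactonisation of the liberated hydroxy acid, ionisation of the allylic alkoxyphosphonium ion with loss of configuration at C6, or protodemetalation of the alkenylcopper intermediate may compete. Fallback (sets out from 20, returns at 24): C–O inversion and C–C formation are separated. Mitsunobu reaction of 20 with 4-nitrobenzoic acid (PPh3, DIAD) gives the inverted 4-nitrobenzoate F6. Methanolysis (K2CO3, MeOH) gives the C6-epimeric alcohol F7. Nickel-catalysed α-hydroalumination as in step 15, quenched with I2, gives the α-iodoalkene F9 by way of the alane F8. Palladium-catalysed carbonylative lactonisation (Pd(PPh3)4, CO 1 atm, Et3N, MeCN, 60 °C) closes the lactone with retention at C6 to give 24.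

3. Step 12 (allenylzinc addition). β-Elimination of the silyloxy group from the allenyl/propargylzinc species, or mismatched double diastereoselection with the C8 stereocentre, may erode the coupling. Fallback (sets out from 15, returns at 18): an isolable covalent allenylboron reagent replaces the transient allenylzinc. Acylation of 15 with methyl chloroformate (pyridine, CH2Cl2) gives the propargylic methyl carbonate F10. Copper-catalysed anti-SN2′ borylation (CuOtBu, Xantphos, B2pin2, THF) gives the allenylboronate F11. Thermal allenylboration of 6 (toluene, rt to 50 °C), through the same closed six-membered transition state, gives 18.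

Further compounds
F1 | step 13 | (5E,7S,8R,9S)-5-{[(tert-butyldiphenylsilyl)oxy]methyl}-8-ethynyl-11-{[(4-methoxybenzyl)oxy]methyl}-9-[(triethylsilyl)oxy]dodeca-1,5,11-trien-7-ol | C=CCC/C(CO[Si](c1ccccc1)(c1ccccc1)C(C)(C)C)=C\[C@H](O)[C@@H](C#C)[C@@H](O[Si](CC)(CC)CC)CC(=C)COCc1ccc(OC)cc1
F2 | step 13 | O,C-bis(diisobutylalumanyl) derivative of F1 (7-O-alumanyl, 8-[1-(diisobutylalumanyl)ethenyl]; configuration as F1) | C=CCC/C(CO[Si](c1ccccc1)(c1ccccc1)C(C)(C)C)=C\[C@H](O[Al](CC(C)C)CC(C)C)[C@@H](C(=C)[Al](CC(C)C)CC(C)C)[C@@H](O[Si](CC)(CC)CC)CC(=C)COCc1ccc(OC)cc1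
F3 | step 13 | (5E,7S,8R,9S)-5-{[(tert-butyldiphenylsilyl)oxy]methyl}-11-{[(4-methoxybenzyl)oxy]methyl}-8-[1-(4,4,5,5-tetramethyl-1,3,2-dioxaborolan-2-yl)ethenyl]-9-[(triethylsilyl)oxy]dodeca-1,5,11-trien-7-ol | C=CCC/C(CO[Si](c1ccccc1)(c1ccccc1)C(C)(C)C)=C\[C@H](O)[C@@H](C(=C)B1OC(C)(C)C(C)(C)O1)[C@@H](O[Si](CC)(CC)CC)CC(=C)COCc1ccc(OC)cc1
F4 | step 13 | open-chain hydroxy acid: F3 with the boronate replaced by CO2H (7S,8R,9S; formed as its potassium salt) | C=CCC/C(CO[Si](c1ccccc1)(c1ccccc1)C(C)(C)C)=C\[C@H](O)[C@@H](C(=C)C(=O)O)[C@@H](O[Si](CC)(CC)CC)CC(=C)COCc1ccc(OC)cc1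
F5 | step 13 | (4R,5R)-5-[(1E)-2-{[(tert-butyldiphenylsilyl)oxy]methyl}hexa-1,5-dien-1-yl]-4-[(1S)-3-{[(4-methoxybenzyl)oxy]methyl}-1-[(triethylsilyl)oxy]but-3-en-1-yl]-3-methylideneoxolan-2-one | C=C1C(=O)O[C@H](/C=C(/CO[Si](c2ccccc2)(c2ccccc2)C(C)(C)C)CCC=C)[C@@H]1[C@@H](O[Si](CC)(CC)CC)CC(=C)COCc1ccc(OC)cc1
F6 | step 16 | (1R,2E,6E,9S,10R)-3-{[(tert-butyldiphenylsilyl)oxy]methyl}-10-ethynyl-7-{[(4-methoxybenzyl)oxy]methyl}-9-[(triethylsilyl)oxy]cyclodeca-2,6-dien-1-yl 4-nitrobenzoate | O=C(O[C@@H]1/C=C(/CO[Si](c2ccccc2)(c2ccccc2)C(C)(C)C)CC/C=C(/COCc2ccc(OC)cc2)C[C@H](O[Si](CC)(CC)CC)[C@@H]1C#C)c1ccc([N+](=O)[O-])cc1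
F7 | step 16 | (1R,2E,6E,9S,10R)-3-{[(tert-butyldiphenylsilyl)oxy]methyl}-10-ethynyl-7-{[(4-methoxybenzyl)oxy]methyl}-9-[(triethylsilyl)oxy]cyclodeca-2,6-dien-1-ol | O[C@@H]1/C=C(/CO[Si](c2ccccc2)(c2ccccc2)C(C)(C)C)CC/C=C(/COCc2ccc(OC)cc2)C[C@H](O[Si](CC)(CC)CC)[C@@H]1C#C
F8 | step 16 | O,C-bis(diisobutylalumanyl) derivative of F7 (1-O-alumanyl, 10-[1-(diisobutylalumanyl)ethenyl]; configuration as F7) | CC(C)C[Al](CC(C)C)O[C@@H]1/C=C(/CO[Si](c2ccccc2)(c2ccccc2)C(C)(C)C)CC/C=C(/COCc2ccc(OC)cc2)C[C@H](O[Si](CC)(CC)CC)[C@@H]1C(=C)[Al](CC(C)C)CC(C)C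
F9 | step 16 | (1R,2E,6E,9S,10R)-3-{[(tert-butyldiphenylsilyl)oxy]methyl}-10-(1-iodoethenyl)-7-{[(4-methoxybenzyl)oxy]methyl}-9-[(triethylsilyl)oxy]cyclodeca-2,6-dien-1-ol | O[C@@H]1/C=C(/CO[Si](c2ccccc2)(c2ccccc2)C(C)(C)C)CC/C=C(/COCc2ccc(OC)cc2)C[C@H](O[Si](CC)(CC)CC)[C@@H]1C(=C)I
F10 | step 12 | (3R,4S)-6-{[(4-methoxybenzyl)oxy]methyl}-4-[(triethylsilyl)oxy]-1-(trimethylsilyl)hept-6-en-1-yn-3-yl methyl carbonate | COC(=O)O[C@H](C#C[Si](C)(C)C)[C@@H](O[Si](CC)(CC)CC)CC(=C)COCc1ccc(OC)cc1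
F11 | step 12 | 2-[(P,4S)-6-{[(4-methoxybenzyl)oxy]methyl}-4-[(triethylsilyl)oxy]-1-(trimethylsilyl)hepta-1,2,6-trien-1-yl]-4,4,5,5-tetramethyl-1,3,2-dioxaborolane | CC1(C)OB(OC1(C)C)C([Si](C)(C)C)=[C@]=C([H])[C@@H](O[Si](CC)(CC)CC)CC(=C)COCc1ccc(OC)cc1
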